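A small charge of protic impurity, 5.00% of the starting material on Tuesday and 10.0% on Friday, changed together with the temperature, so these two runs leave two ways of reckoning open.

the same everywhere: starting material 1.5 M
- Tuesday's: partner 2.1 M; protic impurity 0.075 M; temperature 0 °C; run made earlier
- Friday's: partner 1.5 M; protic impurity 0.15 M; temperature 35 °C; run made earlier
- north: partner 1.50 M; protic impurity 0.0750 M; temperature 25 °C; time 1.5 h
- south-east: partner 1.50 M; protic impurity 0.0750 M; temperature 45 °C; time 1.5 h
- west: partner 1.50 M; protic impurity 0.0750 M; temperature 5 °C; time 1.5 h
- east: partner 1.50 M; protic impurity 0.0750 M; temperature 65 °C; time 1.5 h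

- Tuesday's (time / h: target / %, isomer of the product / %, starting material / %): 0.333: 3.0, 0, 80.8; 0.500: 4.3, 0.4, 72.4; 0.833: 5.4, 3.0, 58.7; 1.33: 5.7, 7.0, 43.0; 2.50: 6.2, 10.3, 24.4; 5.00: 5.7, 14.6, 3.6
- Friday's (time / min: target / %, isomer of the product / %, starting material / %): 4.00: 10.0, 1.9, 13.7; 6.00: 13.7, 2.2, 2.8; 12.0: 13.5, 1.0, 0.2; 25.0: 12.5, 1.7, 0; 50.0: 13.2, 0.9, 0.7

(standard deviation of a reading: 1 percentage point)



1. the best flask by share of target in all that became target or isomer of the product; "all alike" if 1.5 percentage points covers them all (north / south-east / west / east / all alike)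
2. share of target in all that became target or isomer of the product, north
3. share of target in all that became target or isomer of the product, south-east
4. share of target in all that became target or isomer of the product, west
5. share of target in all that became target or isomer of the product, east

The first way lets target follow the impurity. The new flasks hold Tuesday's impurity and Friday's partner, so target is taken from Tuesday's last reading and the pool, target plus isomer of the product, from Friday's last three:

pool = 14.3%, share = 40.0%, alike in north, south-east, west and east.

The second way lets temperature divide the pool. The ratio of isomer of the product to target reads 2.56 on Tuesday and 0.0918 on Friday. Taken as ratios at rest (thermodynamic control), they give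

66.6 kJ mol⁻¹,

the shift heat, the energy that says how steeply the ratio at rest climbs on cooling. Each flask's ratio is Friday's times exp(shift heat / R × (inverse flask temperature − inverse Friday temperature)), and its share is target over pool:

west: ratio 1.51, share 39.8%
north: ratio 0.219, share 82.0%
south-east: ratio 0.0406, share 96.1%
east: ratio 0.00917, share 99.1%

The two ways meet at west and part in the hotter flasks. Neither way is shown to cheat, since impurity, partner and temperature differ together between Tuesday's and Friday's runs, so these readings do not separate them. This reckoning takes the second way as its own choice, not as a proven one, and on that choice names east.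

The forecast, with figures of its own, says: “The target tracks the protic impurity.” It gives north 29% (22% to 40%), south-east 29% (21% to 44%), west 37% (29% to 47%) and east 29% (20% to 48%), and names west as best.

The flasks give north 76.0%, south-east 93.2%, west 41.7% and east 98.1%, so east is best.

    2 partner → homo product (k = 3.39 × 10⁻⁵ L mol⁻¹ s⁻¹, Ea = 76.0 kJ mol⁻¹)
    partner → decomposed reagent (k = 4.71 × 10⁻⁴ s⁻¹, Ea = 75.0 kJ mol⁻¹)
    starting material → intermediate (k = 3.01 × 10⁻⁴ s⁻¹, Ea = 79.0 kJ mol⁻¹)
    starting material + protic impurity → quenched substrate (k = 6.48 × 10⁻⁴ L mol⁻¹ s⁻¹, Ea = 70.0 kJ mol⁻¹)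
    target ⇌ isomer of the product (K = 1.70, k = 7.49 × 10⁻⁴ s⁻¹, Ea = 87.0 kJ mol⁻¹, ΔH = −58.0 kJ mol⁻¹)
    partner + intermediate → target (k = 2.31 × 10⁻⁴ L mol⁻¹ s⁻¹, Ea = 71.0 kJ mol⁻¹)
    (constants at 5 °C)

In east, the step from starting material and protic impurity to quenched substrate makes no difference to the share. The shift heat gave east 99.1%. Carried to the neighbour, the same flask as east run at 40 °C, it gives 94.3%, and that neighbour holds 90.7%.

The runs are calculated from invented constants; the scatter is artificial.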